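The route rests on cutting the aryl–vinyl bond of the caffeate, between C-3 of the propenoate and C-1 of the 3,4-dihydroxyphenyl ring. A Mizoroki–Heck arylation of the terpenyl acrylate with unprotected 4-iodocatechol forms this bond in the last step, fixes the E-alkene and releases the target directly; it exploits the electron-poor terminal CH2 of the acrylate. The acrylate is built from a boat-type Claisen rearrangement of the (R)-3-methylcyclohex-2-enyl enol ether of 2-methylcyclopentanone, which relays one carbinol stereocentre to both vicinal quaternary carbons; hydroboration, α-methylation, dehydrogenation and a CBS reduction then shape the 2-methylcyclohex-2-enol ring.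

Key step: step 12

Remark: 4-iodobenzene-1,2-diol is taken as a purchasable compound; stereocentres that are created in 5, 8, 9 and 12 and erased again later are drawn without descriptors.

Step 1
Reactants: 1 3-methylcyclohex-2-en-1-one
Product: 2 (1R)-3-methylcyclohex-2-en-1-ol
Conditions: (S)-1-methyl-3,3-diphenyltetrahydro-1H,3H-pyrrolo[1,2-c][1,3,2]oxazaborole ((S)-Me-CBS, 10 mol %), catecholborane, toluene, −78 °C; H2O work-up
Reagents that add atoms: none
Why: CBS reduction, in which the oxazaborolidine–borane complex binds the carbonyl with the alkenyl arm as the larger group and delivers hydride to one face, so that the (S)-catalyst should give the (R)-allylic alcohol by 1,2-reduction.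

Step 2
Reactants: 3 2-methylcyclopentan-1-one (racemic)
Product: 4 1,1-dimethoxy-2-methylcyclopentane
Conditions: HC(OMe)3, MeOH, TsOH·H2O (cat.), rt
Reagents that add atoms: trimethyl orthoformate COC(OC)OC; methanol CO
Why: Acid-catalysed ketalisation driven to completion because the orthoformate consumes the water formed; the racemic C-2 becomes sp2 in the next step.

Step 3
Reactants: 2 (1R)-3-methylcyclohex-2-en-1-ol; 4 1,1-dimethoxy-2-methylcyclopentane
Product: 7 (2R)-2-methyl-2-[(1S)-1-methylcyclohex-2-en-1-yl]cyclopentan-1-one, via mixed methyl allyl ketal 5 (not isolated), via allyl enol ether 6 (not isolated)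
Conditions: 4 (4 equiv), 2,4-dinitrophenol (5 mol %), mesitylene, 160 °C, MeOH distilled off
Reagents that add atoms: none
Why: Ketal Claisen rearrangement, in which acid-catalysed exchange gives 5, loss of methanol toward the more substituted α-carbon gives the tetrasubstituted enol ether 6, and the [3,3]-shift joins the two fully substituted carbons on the ring face that carried the oxygen (fixing the cyclohexenyl quaternary centre) through the boat-like transition state expected for a cyclohex-2-enyl vinyl ether substituted at the oxygen-bearing vinyl carbon, since a chair would stack the cyclopentene ring over the cyclohexene ring (fixing the cyclopentanone quaternary centre).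

Step 4
Reactants: 7 (2R)-2-methyl-2-[(1S)-1-methylcyclohex-2-en-1-yl]cyclopentan-1-one
Product: 8 (2R)-2-methyl-2-[(1S)-1-methylcyclohex-2-en-1-yl]-1-[(trimethylsilyl)methyl]cyclopentan-1-ol (mixture at C-1)
Conditions: Me3SiCH2Li, CeCl3, THF, −78 °C to 0 °C; aq. NH4Cl
Reagents that add atoms: (trimethylsilyl)methyllithium [Li]C[Si](C)(C)C
Why: First half of a Peterson olefination, in which the organocerium reagent adds to the hindered, enolisable ketone without enolisation and the β-hydroxysilane masks the later exocyclic methylene against the coming hydroboration; the carbinol configuration is irrelevant.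

Step 5
Reactants: 8 (2R)-2-methyl-2-[(1S)-1-methylcyclohex-2-en-1-yl]-1-[(trimethylsilyl)methyl]cyclopentan-1-ol
Product: 9 (3S)-3-{(1R)-2-hydroxy-1-methyl-2-[(trimethylsilyl)methyl]cyclopentyl}-3-methylcyclohexan-1-ol (mixture at both carbinol carbons)
Conditions: BH3·THF, THF, 0 °C to rt; then NaOH, H2O2, 0 °C to rt
Reagents that add atoms: hydrogen peroxide OO
Why: Brown hydroboration–oxidation, in which borane adds syn to the ring alkene with boron on the carbon remote from the quaternary centre and oxidation with retention gives the secondary alcohol, whose configuration is erased in step 7.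

Step 6
Reactants: 9 (3S)-3-{(1R)-2-hydroxy-1-methyl-2-[(trimethylsilyl)methyl]cyclopentyl}-3-methylcyclohexan-1-ol
Product: 10 (3S)-3-methyl-3-[(1S)-1-methyl-2-methylidenecyclopentyl]cyclohexan-1-ol (mixture at C-1)
Conditions: KH, THF, 0 °C to 40 °C
Reagents that add atoms: none
Why: Peterson olefination, in which the potassium β-silyl alkoxide undergoes syn-elimination of trimethylsilanolate and gives the exocyclic methylene regiospecifically next to the quaternary carbon.

Step 7
Reactants: 10 (3S)-3-methyl-3-[(1S)-1-methyl-2-methylidenecyclopentyl]cyclohexan-1-ol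
Product: 11 (3S)-3-methyl-3-[(1S)-1-methyl-2-methylidenecyclopentyl]cyclohexan-1-one
Conditions: Dess–Martin periodinane, CH2Cl2, 0 °C to rt
Reagents that add atoms: none
Why: Dess–Martin oxidation of the secondary alcohol under mild conditions that leave the 1,1-disubstituted alkene untouched.

Step 8
Reactants: 11 (3S)-3-methyl-3-[(1S)-1-methyl-2-methylidenecyclopentyl]cyclohexan-1-one
Product: 12 (5S)-2,5-dimethyl-5-[(1S)-1-methyl-2-methylidenecyclopentyl]cyclohexan-1-one (mixture at C-2)
Conditions: LiN(i-Pr)2 (LDA), THF, −78 °C; MeI, DMPU, −78 °C to −30 °C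
Reagents that add atoms: iodomethane CI
Why: Kinetic enolate alkylation, in which LDA deprotonates the α-carbon remote from the quaternary centre and the lithium enolate is methylated there; the new methine forms as an epimer mixture that is erased in step 9.

Step 9
Reactants: 12 (5S)-2,5-dimethyl-5-[(1S)-1-methyl-2-methylidenecyclopentyl]cyclohexan-1-one
Product: 13 (5S)-2,5-dimethyl-5-[(1S)-1-methyl-2-methylidenecyclopentyl]cyclohex-2-en-1-one
Conditions: IBX, DMSO, 70 °C
Reagents that add atoms: none
Why: IBX-mediated ketone dehydrogenation through the more substituted enol, the only one with a β-hydrogen because the other α-carbon adjoins the quaternary centre, should give the 2-methylcyclohex-2-enone.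

Step 10
Reactants: 13 (5S)-2,5-dimethyl-5-[(1S)-1-methyl-2-methylidenecyclopentyl]cyclohex-2-en-1-one
Product: 14 (1S,5S)-2,5-dimethyl-5-[(1S)-1-methyl-2-methylidenecyclopentyl]cyclohex-2-en-1-ol
Conditions: (R)-1-methyl-3,3-diphenyltetrahydro-1H,3H-pyrrolo[1,2-c][1,3,2]oxazaborole ((R)-Me-CBS, 20 mol %), catecholborane, toluene, −78 °C; H2O work-up
Reagents that add atoms: none
Why: CBS reduction under catalyst control, in which the 2-methylalkenyl arm acts as the larger group so that the (R)-catalyst should give the (1S)-alcohol (hydroxyl cis to the cyclopentyl group), while catecholborane at −78 °C does not hydroborate the exocyclic alkene.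

Step 11
Reactants: 14 (1S,5S)-2,5-dimethyl-5-[(1S)-1-methyl-2-methylidenecyclopentyl]cyclohex-2-en-1-ol
Product: 15 (1S,5S)-2,5-dimethyl-5-[(1S)-1-methyl-2-methylidenecyclopentyl]cyclohex-2-en-1-yl prop-2-enoate
Conditions: acryloyl chloride, i-Pr2NEt, 4-(dimethylamino)pyridine (cat.), CH2Cl2, −20 °C to 0 °C
Reagents that add atoms: acryloyl chloride C=CC(=O)Cl
Why: DMAP-catalysed esterification of the secondary allylic alcohol with the acid chloride at low temperature, with retention at the carbinol carbon.

Step 12
Reactants: 15 (1S,5S)-2,5-dimethyl-5-[(1S)-1-methyl-2-methylidenecyclopentyl]cyclohex-2-en-1-yl prop-2-enoate; 16 4-iodobenzene-1,2-diol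
Product: 17 (1S,5S)-2,5-dimethyl-5-[(1S)-1-methyl-2-methylidenecyclopentyl]cyclohex-2-en-1-yl (2E)-3-(3,4-dihydroxyphenyl)prop-2-enoate
Conditions: Pd(OAc)2 (5 mol %), n-Bu4NCl, NaHCO3, DMF, 50 °C, argon
Reagents that add atoms: none
Why: Mizoroki–Heck reaction, in which zerovalent palladium formed in situ inserts into the C–I bond of 16, the arylpalladium iodide adds syn across the acrylate C=C with the aryl group going to the terminal CH2 carbon, and syn β-hydride elimination releases the cinnamate while NaHCO3 regenerates the catalyst. The closest known reaction type is the phosphine-free (Jeffery) Heck arylation of acrylates with iodophenols. No ring is closed and no stereocentre is formed; the E geometry follows from the elimination conformer that keeps aryl and ester anti. The step needs regioselectivity for the β-carbon, secured by the polarisation and the unhindered terminus of the acrylate, and chemoselectivity over the trisubstituted ring alkene and the hindered exocyclic methylene, secured by their electron-rich, substituted character. Ionisation of the allylic ester should be suppressed by the absence of phosphine and the fast oxidative addition of the aryl iodide, and the weak base keeps the catechol protonated so that the free hydroxyl groups should be tolerated.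

Compound list
1 | 3-methylcyclohex-2-en-1-one | CC1=CC(=O)CCC1 | starting material
2 | (1R)-3-methylcyclohex-2-en-1-ol | CC1=C[C@H](O)CCC1 | intermediate
3 | 2-methylcyclopentan-1-one (racemic) | CC1CCCC1=O | starting material
4 | 1,1-dimethoxy-2-methylcyclopentane | COC1(OC)CCCC1C | intermediate
5 | 1-methoxy-2-methyl-1-{[(1R)-3-methylcyclohex-2-en-1-yl]oxy}cyclopentane (mixed ketal, mixture at the cyclopentane centres) | CC1=C[C@H](OC2(OC)CCCC2C)CCC1 | intermediate
6 | 1-methyl-2-{[(1R)-3-methylcyclohex-2-en-1-yl]oxy}cyclopent-1-ene | CC1=C[C@H](OC2=C(C)CCC2)CCC1 | intermediate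
7 | (2R)-2-methyl-2-[(1S)-1-methylcyclohex-2-en-1-yl]cyclopentan-1-one | O=C1CCC[C@]1(C)[C@@]1(C)CCCC=C1 | intermediate
8 | (2R)-2-methyl-2-[(1S)-1-methylcyclohex-2-en-1-yl]-1-[(trimethylsilyl)methyl]cyclopentan-1-ol (mixture at C-1) | C[Si](C)(C)CC1(O)CCC[C@]1(C)[C@@]1(C)CCCC=C1 | intermediate
9 | (3S)-3-{(1R)-2-hydroxy-1-methyl-2-[(trimethylsilyl)methyl]cyclopentyl}-3-methylcyclohexan-1-ol (mixture at both carbinol carbons) | C[Si](C)(C)CC1(O)CCC[C@]1(C)[C@@]1(C)CCCC(O)C1 | intermediate
10 | (3S)-3-methyl-3-[(1S)-1-methyl-2-methylidenecyclopentyl]cyclohexan-1-ol (mixture at C-1) | C=C1CCC[C@]1(C)[C@@]1(C)CCCC(O)C1 | intermediate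
11 | (3S)-3-methyl-3-[(1S)-1-methyl-2-methylidenecyclopentyl]cyclohexan-1-one | C=C1CCC[C@]1(C)[C@@]1(C)CCCC(=O)C1 | intermediate
12 | (5S)-2,5-dimethyl-5-[(1S)-1-methyl-2-methylidenecyclopentyl]cyclohexan-1-one (mixture at C-2) | C=C1CCC[C@]1(C)[C@@]1(C)CCC(C)C(=O)C1 | intermediate
13 | (5S)-2,5-dimethyl-5-[(1S)-1-methyl-2-methylidenecyclopentyl]cyclohex-2-en-1-one | C=C1CCC[C@]1(C)[C@@]1(C)CC=C(C)C(=O)C1 | intermediate
14 | (1S,5S)-2,5-dimethyl-5-[(1S)-1-methyl-2-methylidenecyclopentyl]cyclohex-2-en-1-ol | C=C1CCC[C@]1(C)[C@@]1(C)CC=C(C)[C@@H](O)C1 | intermediate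
15 | (1S,5S)-2,5-dimethyl-5-[(1S)-1-methyl-2-methylidenecyclopentyl]cyclohex-2-en-1-yl prop-2-enoate | C=C1CCC[C@]1(C)[C@@]1(C)CC=C(C)[C@@H](OC(=O)C=C)C1 | intermediate
16 | 4-iodobenzene-1,2-diol | Oc1ccc(I)cc1O | starting material
17 | (1S,5S)-2,5-dimethyl-5-[(1S)-1-methyl-2-methylidenecyclopentyl]cyclohex-2-en-1-yl (2E)-3-(3,4-dihydroxyphenyl)prop-2-enoate | C=C1CCC[C@]1(C)[C@@]1(C)CC=C(C)[C@@H](OC(=O)/C=C/c2ccc(O)c(O)c2)C1 | target

Total step count: 12. Longest linear sequence: 11 steps (1 to 17 through steps 1 and 3–12; equally 3 to 17 through steps 2–12).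

Steps most likely to fail

Step 3 (ketal Claisen). Methanol may be lost toward the CH2 side of the mixed ketal, so that the rearrangement forms a tertiary instead of a quaternary cyclopentanone carbon. The hot acidic medium may also ionise the allylic C–O bond, which would erode enantiopurity or cause elimination, and some material may leak through the chair transition state. The fallback sets out from 3 (and uses 2) and comes back to the route at 7. Condensation of 3 with hydrazine hydrate gives 2-methylcyclopentanone hydrazone F1. Barton iodination (I2, 1,1,3,3-tetramethylguanidine, Et2O) converts it into 1-iodo-2-methylcyclopent-1-ene F2, which is freed from any regioisomer. Copper-catalysed C–O coupling of F2 with 2 (CuI, 3,4,7,8-tetramethyl-1,10-phenanthroline, Cs2CO3, toluene, 110 °C) should give enol ether 6 under basic conditions with the double bond fixed in place. Further heating to 150 °C lets the Claisen rearrangement run to 7.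

Step 12 (Heck coupling). The free catechol may chelate or be oxidised by the palladium catalyst and stall turnover, and the allylic ester may ionise on zerovalent palladium. The fallback sets out from 16 and comes back at 17. Silylation of 16 (t-BuMe2SiCl, imidazole, DMF) gives 4-iodo-1,2-bis(tert-butyldimethylsilyloxy)benzene F3. Heck coupling of F3 with 15 under the palladium conditions of step 12 gives the bis(tert-butyldimethylsilyl) ether of the target F4. Treatment with n-Bu4NF buffered with AcOH (THF, 0 °C) removes both silyl groups to give 17.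

Step 10 (CBS reduction). Facial selectivity may be poor, because the catalyst has to deliver hydride to the carbonyl face shielded by the axial C-5 methyl group (a mismatched case). The fallback sets out from 13 and comes back at 15. Reduction of 13 with (i-Bu)2AlH (toluene, −78 °C), which should attack from the face opposite the axial methyl group, gives (1R,5S)-2,5-dimethyl-5-[(1S)-1-methyl-2-methylidenecyclopentyl]cyclohex-2-en-1-ol F5. A Mitsunobu reaction of F5 with acrylic acid (PPh3, diisopropyl azodicarboxylate, THF, 0 °C) inverts C-1 and installs the acrylate in one operation, giving 15.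

Further compounds
F1 | step 3 | 2-methylcyclopentanone hydrazone | CC1CCCC1=NN
F2 | step 3 | 1-iodo-2-methylcyclopent-1-ene | CC1=C(I)CCC1
F3 | step 12 | 4-iodo-1,2-bis(tert-butyldimethylsilyloxy)benzene | CC(C)(C)[Si](C)(C)Oc1ccc(I)cc1O[Si](C)(C)C(C)(C)C
F4 | step 12 | (1S,5S)-2,5-dimethyl-5-[(1S)-1-methyl-2-methylidenecyclopentyl]cyclohex-2-en-1-yl (2E)-3-[3,4-bis(tert-butyldimethylsilyloxy)phenyl]prop-2-enoate | C=C1CCC[C@]1(C)[C@@]1(C)CC=C(C)[C@@H](OC(=O)/C=C/c2ccc(O[Si](C)(C)C(C)(C)C)c(O[Si](C)(C)C(C)(C)C)c2)C1
F5 | step 10 | (1R,5S)-2,5-dimethyl-5-[(1S)-1-methyl-2-methylidenecyclopentyl]cyclohex-2-en-1-ol | C=C1CCC[C@]1(C)[C@@]1(C)CC=C(C)[C@H](O)C1
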